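All runs are calculated for an exercise, noise included.

If a fixed amount of L is lost on charging and the rate of E -> G is proportional to the L left over (a titrated catalyst, in the usual term), then two runs at one [E] give the order in [L] at the higher charge. I wanted that number first.

| flask | E | L | time |
|---|---|---|---|
| red | 0.800 M | 0.00400 M |  |
| grey | 0.800 M | 0.00200 M |  |
| violet | 1.60 M | 0.00400 M |  |
| amber | 0.800 M | 0.00400 M | 16 min |

- red run (time / min: [G] / M): 1.1: 0.105; 2.3: 0.192; 3.4: 0.264; 4.5: 0.305; 5.6: 0.351; 6.8: 0.361; 7.9: 0.421
- grey run (time / min: [G] / M): 1.1: 0.005; 2.3: 0.007; 3.4: 0.027; 4.5: 0.041; 5.6: 0.040; 6.8: 0.047; 7.9: 0.039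
- violet run (time / min: [G] / M): 1.1: 0.152; 2.3: 0.297; 3.4: 0.372; 4.5: 0.467; 5.6: 0.531; 6.8: 0.567; 7.9: 0.624

(standard deviation of a reading: 0.008 M)

- Overall: E -> G, with L as catalyst.
- Constant volume, constant temperature.
- The analysis sees a species whether free or bound.
- An order is taken over about fifteen percent of the charge, up and down.

- the exponent of [L] in the starting rate at the charge of the red run (at the point where two percent of the E have become G)
- the exponent of [E] in the starting rate at the charge of the red run (at the point where two percent of the E have become G) (one fixed amount of G, the same in the runs compared)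
- G in the amber run at 16 min, as a share of the E charged

Let ρ be the rate of the red run over that of the grey run. The algebra gives the order at the red charge as a ceiling, the red [L] over the difference of the two charges, 2.00, times one minus the inverse of ρ.

I went through the inputs in turn. The ceiling of 2.00 is reckoned from the charges, which carry no stated scatter. The red slope to the first reading, 0.0955 M min⁻¹, carries 7.62% from that reading. The grey slope to 4.5 min, 0.00911 M min⁻¹, carries 19.5%. Together they read ρ as 10.5. The red slope is averaged over more G than the grey one, and the red curve bends, so I took this ρ as a low reading. That mattered little, since ρ enters through its inverse: doubling it raised the order by 0.0952, and halving it lowered the order by 0.190. My reckoning therefore stood on the proportionality, which two charges could not test, and gave an order in [L] of 1.81.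

The forecast gave 1.9 for [L], 0.65 for [E] and 63% for the amber run, reading “a fixed poison of about 0.0018 M titrating L”, and its order in [L] stood a little above mine.

The simulation gave 1.9 for [L], 0.61 for [E] and 68.7% for the amber run at 16 min.

    L + E ⇌ LE, settled at all times (0.9920 M⁻¹)
    LE ⇌ G + L (155.4 min⁻¹, 7.080 M⁻¹ min⁻¹)
    L + G ⇌ LG, settled at all times (8.550 M⁻¹)
    L + Qa → Qe

At one amount of G, the grey run went at 0.052 of the rate of the red run, a ρ of 19.2. Under the ceiling of 2.00, that ρ gave an order of 1.90 for the red run, so I reckoned 0.00211 M of L, free and bound together, left over there. With the same amount lost from the grey run, I reckoned 1.10 × 10⁻⁴ M left over, 5.50% of the grey charge.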